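**Retrosynthetic overview**

1. Locants used: ring A (cyclohexane) = C5 (CH–isopropenyl), C6 (CH–O), C7 (CH), C8 (CH–O-acyl), C9 (CH2), C10 (C(CH3)(vinyl)); ring B (γ-lactone) = C6–O–C12(=O)–C11(CH3)(OAc)–C7.
2. Target ⇒ C11 acetylation, C8 ester by Mitsunobu inversion, C8 ketone reduction and desilylation ⇒ tricyclic silyl enol ether 14.
3. 14 ⇒ intramolecular Diels–Alder reaction of the acyclic pentaene ester 13, which forms C6–C7 and C5–C10, closes rings A and B together and sets C5, C6, C7 and C10 at once.
4. Enabling feature: ring B spans the C6–C7 bond of ring A, so its O–C12(=O)–C11 chain is a built-in three-atom tether between a C5=C6 enol-ester dienophile and a C7=C8–C9=C10 2-oxy-diene; the oxygens on C11 and C8 stand 1,3 across C7, so one Si(iPr)2 unit can tie them into a temporary six-membered ring C that fixes the diene geometry and face.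
5. 13 ⇒ (S)-citramalic acid (C7, C8, C11, C12, C13) + propynyl unit (C9, C10, C14) + vinyl unit (C1, C2) + 2-methylbut-1-en-3-yne (C3–C6, C15); ring order: temporary ring C (step 6), rings A and B together (step 7), ring C removed (step 8).

Key step: step 7

Remark: (S)-citramalic acid (1) is taken as a purchasable chiral-pool acid; its quaternary carbinol carbon becomes C11 of the target with unchanged (S) configuration.

**Route**

Step 1
Reactants: 1 (S)-citramalic acid; 2 2,2-dimethoxypropane
Product: 3 2-[(4S)-2,2,4-trimethyl-5-oxo-1,3-dioxolan-4-yl]acetic acid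
Conditions: 2 (3 equiv), TsOH·H2O (cat.), acetone, rt
Reagents that add atoms: 2,2-dimethoxypropane (2), COC(C)(C)OC
Why: Acid-catalysed transacetalisation (acetonide formation) closes the five-membered 1,3-dioxolan-4-one on the α-hydroxy acid unit in preference to a six-membered ring through the β-carboxyl group, so the CH2CO2H group stays free and the quaternary stereocentre is untouched.

Step 2
Reactants: 3 2-[(4S)-2,2,4-trimethyl-5-oxo-1,3-dioxolan-4-yl]acetic acid; 4 tributyl(prop-1-yn-1-yl)stannane
Product: 6 (5S)-2,2,5-trimethyl-5-(2-oxopent-3-yn-1-yl)-1,3-dioxolan-4-one, via acid chloride 5 (not isolated)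
Conditions: (COCl)2, DMF (cat.), CH2Cl2, 0 °C to rt; concentrate; then 4, Pd(PPh3)2Cl2 (cat.), ClCH2CH2Cl, 70 °C
Reagents that add atoms: tributyl(prop-1-yn-1-yl)stannane (4), CC#C[Sn](CCCC)(CCCC)CCCC
Why: Acid chloride formation followed by a Stille acyl cross-coupling with the alkynylstannane gives the ynone under neutral conditions that the acid-labile dioxolanone and the β-alkoxy ketone should tolerate.

Step 3
Reactants: 6 (5S)-2,2,5-trimethyl-5-(2-oxopent-3-yn-1-yl)-1,3-dioxolan-4-one; 7 vinylmagnesium bromide
Product: 8 (5S)-2,2,5-trimethyl-5-[(3E)-4-methyl-2-oxohexa-3,5-dien-1-yl]-1,3-dioxolan-4-one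
Conditions: CH2=CHMgBr, CuBr·SMe2 (1:1), THF, −78 °C; AcOH, −78 °C
Reagents that add atoms: vinylmagnesium bromide (7), C=C[Mg]Br
Why: Conjugate syn-carbocupration of the ynone places the vinyl group trans to the carbonyl, and low-temperature protonation of the allenolate should give the (E)-dienone, which is also the thermodynamically preferred isomer because the (Z)-dienone suffers a vinyl–acyl clash.

Step 4
Reactants: 8 (5S)-2,2,5-trimethyl-5-[(3E)-4-methyl-2-oxohexa-3,5-dien-1-yl]-1,3-dioxolan-4-one
Product: 9 (2S,5E)-2-hydroxy-2,6-dimethyl-4-oxoocta-5,7-dienoic acid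
Conditions: 1 M HCl (aq), THF, rt
Reagents that add atoms: water, O
Why: Aqueous acid hydrolysis of the acetonide-type dioxolanone, which is both an acetal and an activated ester, releases the α-hydroxy acid, while the tertiary alcohol next to the carboxyl group should neither ionise nor dehydrate under these mild conditions.

Step 5
Reactants: 9 (2S,5E)-2-hydroxy-2,6-dimethyl-4-oxoocta-5,7-dienoic acid; 10 2-methylbut-1-en-3-yne
Product: 11 (1Z)-3-methylbuta-1,3-dien-1-yl (2S,5E)-2-hydroxy-2,6-dimethyl-4-oxoocta-5,7-dienoate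
Conditions: Ru(η3-CH2C(CH3)CH2)2(Ph2P(CH2)4PPh2) (2 mol %), 10 (3 equiv), PhMe, 60 °C, sealed tube
Reagents that add atoms: 2-methylbut-1-en-3-yne (10), C=C(C)C#C
Why: Ruthenium-vinylidene-mediated anti-Markovnikov hydro-oxycarbonylation of the terminal alkyne delivers the enol ester by net trans addition, which sets the (Z) geometry of the C5=C6 bond, and the hindered tertiary alcohol and the dienone are not expected to compete as nucleophiles.

Step 6
Reactants: 11 (1Z)-3-methylbuta-1,3-dien-1-yl (2S,5E)-2-hydroxy-2,6-dimethyl-4-oxoocta-5,7-dienoate; 12 diisopropylsilyl bis(trifluoromethanesulfonate)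
Product: 13 (1Z)-3-methylbuta-1,3-dien-1-yl (4S)-4-methyl-6-[(1E)-2-methylbuta-1,3-dien-1-yl]-2,2-di(propan-2-yl)-4H-1,3,2-dioxasiline-4-carboxylate
Conditions: iPr2Si(OTf)2, Et3N, CH2Cl2, −78 to 0 °C
Reagents that add atoms: diisopropylsilyl bis(trifluoromethanesulfonate) (12), CC(C)[Si](OS(=O)(=O)C(F)(F)F)(OS(=O)(=O)C(F)(F)F)C(C)C
Why: Silyl triflate/amine soft enolisation with a bifunctional silane, in which one Si–OTf bond silylates the ketone oxygen with kinetic deprotonation at the α' carbon C7 and the other captures the tertiary C11 hydroxyl, should close the six-membered 4H-1,3,2-dioxasiline (ring C) and thereby fix the 2-silyloxy diene with C11 cis to the enol oxygen.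

Step 7
Reactants: 13 (1Z)-3-methylbuta-1,3-dien-1-yl (4S)-4-methyl-6-[(1E)-2-methylbuta-1,3-dien-1-yl]-2,2-di(propan-2-yl)-4H-1,3,2-dioxasiline-4-carboxylate
Product: 14 cis-fused tricyclic cycloadduct, (3S,3aR,6S,7R,7aR)-6-ethenyl-3,6-dimethyl-7-(prop-1-en-2-yl)-3a,6,7,7a-tetrahydro-1-benzofuran-2(3H)-one whose C3 oxygen and C4 enol oxygen (C4=C5 double bond) are bridged by Si(iPr)2; H3a, H7a, H7 and the C6 methyl lie on one face
Conditions: PhMe (0.005 M), BHT (cat.), 160 °C, sealed tube
Reagents that add atoms: none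
Why: Thermal type 1 intramolecular Diels–Alder reaction, a concerted suprafacial [4+2] cycloaddition of the 2-silyloxy diene C7=C8–C9=C10 with the enol-ester double bond C5=C6 that forms C6–C7 and C5–C10; the closest known class is the cycloaddition of ester-tethered 1,3,8-nonatrienes to cis-fused bicyclic γ-lactones. Ring A closes by the [4+2] event itself and ring B closes through the three-atom O–C12(=O)–C11 tether as the C6–C7 bond forms, with the tether folded under the diene (endo) so that the ring fusion is cis. C7 is controlled by C11 through ring C, which holds the C11–O bond in the diene plane and the ester carbonyl perpendicular to it, so the dienophile can only reach the face that carries the carbonyl; C6 follows from the endo tether, C5 from the (Z) geometry of the dienophile (isopropenyl cis to oxygen) and C10 from the (E) geometry of C9=C10 (vinyl outside, methyl inside), all by suprafacial addition. The step needs site selectivity among five C=C bonds, which the tether secures because every other pairing would close a seven-membered or larger ring or would use the (Z)-dienyl ester as a diene tethered at its inside position, and it needs endo (cis) over exo (trans) fusion, which the short tether with its planar ester and the fused ring C should favour. The geminal substitution at C11, the restricted rotamers and the electron-rich diene are counted on to offset the unactivated dienophile, the inside methyl group and the s-cis ester requirement, while high dilution and a radical inhibitor suppress intermolecular cycloaddition and polymerisation.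

Step 8
Reactants: 14 cis-fused tricyclic cycloadduct
Product: 15 (3S,3aS,6S,7R,7aR)-6-ethenyl-3-hydroxy-3,6-dimethyl-7-(prop-1-en-2-yl)hexahydro-1-benzofuran-2,4-dione
Conditions: HF·pyridine, pyridine, THF, 0 °C to rt
Reagents that add atoms: none
Why: Fluoride-induced cleavage of both Si–O bonds (protodesilylation of the silyl enol ether with protonation at C9, which is not a stereocentre, and release of the tertiary alcohol) under buffered acidic conditions that should avoid retro-aldol cleavage and β-elimination of the β-acyloxy ketone.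

Step 9
Reactants: 15 (3S,3aS,6S,7R,7aR)-6-ethenyl-3-hydroxy-3,6-dimethyl-7-(prop-1-en-2-yl)hexahydro-1-benzofuran-2,4-dione
Product: 16 (3S,3aS,4S,6S,7R,7aR)-6-ethenyl-3,4-dihydroxy-3,6-dimethyl-7-(prop-1-en-2-yl)hexahydro-1-benzofuran-2(3H)-one
Conditions: LiBH(s-Bu)3, THF, −78 °C; AcOH, −78 °C
Reagents that add atoms: none
Why: Hydride reduction under steric approach control: in the chair of ring A with the C5 and C7 substituents equatorial, the axial trajectory to C8 is blocked by the syn-axial C6–O bond and the axial C10 vinyl group, so the bulky borohydride should attack from the face that carries H5, H6 and H7 and give the axial (4S) alcohol cis to the lactone, while the lactone survives at −78 °C.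

Step 10
Reactants: 16 (3S,3aS,4S,6S,7R,7aR)-6-ethenyl-3,4-dihydroxy-3,6-dimethyl-7-(prop-1-en-2-yl)hexahydro-1-benzofuran-2(3H)-one; 17 3-methylbut-3-enoic acid
Product: 18 (3S,3aS,4R,6S,7R,7aR)-6-ethenyl-3-hydroxy-3,6-dimethyl-2-oxo-7-(prop-1-en-2-yl)octahydro-1-benzofuran-4-yl 3-methylbut-3-enoate
Conditions: PPh3, DIAD, PhMe, 0 °C to rt
Reagents that add atoms: 3-methylbut-3-enoic acid (17), C=C(C)CC(=O)O
Why: Mitsunobu esterification, in which SN2 displacement of the oxyphosphonium group by the carboxylate from the open face inverts C8 to the equatorial (4R) ester of the target, while the tertiary alcohol cannot be activated and the neutral conditions should leave the β,γ-unsaturated acyl group unconjugated.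

Step 11
Reactants: 18 (3S,3aS,4R,6S,7R,7aR)-6-ethenyl-3-hydroxy-3,6-dimethyl-2-oxo-7-(prop-1-en-2-yl)octahydro-1-benzofuran-4-yl 3-methylbut-3-enoate; 19 acetic anhydride
Product: 20 (3S,3aS,4R,6S,7R,7aR)-3-(acetyloxy)-6-ethenyl-3,6-dimethyl-2-oxo-7-(prop-1-en-2-yl)octahydro-1-benzofuran-4-yl 3-methylbut-3-enoate
Conditions: Ac2O, DMAP, Et3N, CH2Cl2, rt
Reagents that add atoms: acetic anhydride (19), CC(=O)OC(C)=O
Why: DMAP-catalysed acylation of the tertiary α-hydroxy lactone with acetic anhydride completes the target without touching any stereocentre.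

**Compound list**

1 | (S)-citramalic acid, (2S)-2-hydroxy-2-methylbutanedioic acid | C[C@](O)(CC(=O)O)C(=O)O | starting material
2 | 2,2-dimethoxypropane | COC(C)(C)OC | starting material
3 | 2-[(4S)-2,2,4-trimethyl-5-oxo-1,3-dioxolan-4-yl]acetic acid | C[C@@]1(CC(=O)O)OC(C)(C)OC1=O | intermediate
4 | tributyl(prop-1-yn-1-yl)stannane | CC#C[Sn](CCCC)(CCCC)CCCC | starting material
5 | 2-[(4S)-2,2,4-trimethyl-5-oxo-1,3-dioxolan-4-yl]acetyl chloride | C[C@@]1(CC(=O)Cl)OC(C)(C)OC1=O | intermediate
6 | (5S)-2,2,5-trimethyl-5-(2-oxopent-3-yn-1-yl)-1,3-dioxolan-4-one | C[C@@]1(CC(=O)C#CC)OC(C)(C)OC1=O | intermediate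
7 | vinylmagnesium bromide | C=C[Mg]Br | starting material
8 | (5S)-2,2,5-trimethyl-5-[(3E)-4-methyl-2-oxohexa-3,5-dien-1-yl]-1,3-dioxolan-4-one | C[C@@]1(CC(=O)/C=C(\C)C=C)OC(C)(C)OC1=O | intermediate
9 | (2S,5E)-2-hydroxy-2,6-dimethyl-4-oxoocta-5,7-dienoic acid | C[C@](O)(CC(=O)/C=C(\C)C=C)C(=O)O | intermediate
10 | 2-methylbut-1-en-3-yne | C=C(C)C#C | starting material
11 | (1Z)-3-methylbuta-1,3-dien-1-yl (2S,5E)-2-hydroxy-2,6-dimethyl-4-oxoocta-5,7-dienoate | C[C@](O)(CC(=O)/C=C(\C)C=C)C(=O)O/C=C\C(C)=C | intermediate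
12 | diisopropylsilyl bis(trifluoromethanesulfonate) | CC(C)[Si](OS(=O)(=O)C(F)(F)F)(OS(=O)(=O)C(F)(F)F)C(C)C | starting material
13 | (1Z)-3-methylbuta-1,3-dien-1-yl (4S)-4-methyl-6-[(1E)-2-methylbuta-1,3-dien-1-yl]-2,2-di(propan-2-yl)-4H-1,3,2-dioxasiline-4-carboxylate | C[C@]1(C(=O)O/C=C\C(C)=C)O[Si](C(C)C)(C(C)C)OC(/C=C(\C)C=C)=C1 | intermediate
14 | cis-fused tricyclic cycloadduct, (3S,3aR,6S,7R,7aR)-6-ethenyl-3,6-dimethyl-7-(prop-1-en-2-yl)-3a,6,7,7a-tetrahydro-1-benzofuran-2(3H)-one with the C3 oxygen and the C4 enol oxygen bridged by Si(iPr)2 | C=C[C@]1(C)C=C2O[Si](C(C)C)(C(C)C)O[C@]3(C)C(=O)O[C@H]([C@@H]1C(=C)C)[C@H]23 | intermediate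
15 | (3S,3aS,6S,7R,7aR)-6-ethenyl-3-hydroxy-3,6-dimethyl-7-(prop-1-en-2-yl)hexahydro-1-benzofuran-2,4-dione | C=C[C@]1(C)CC(=O)[C@H]2[C@H](OC(=O)[C@@]2(C)O)[C@@H]1C(=C)C | intermediate
16 | (3S,3aS,4S,6S,7R,7aR)-6-ethenyl-3,4-dihydroxy-3,6-dimethyl-7-(prop-1-en-2-yl)hexahydro-1-benzofuran-2(3H)-one | C=C[C@]1(C)C[C@H](O)[C@H]2[C@H](OC(=O)[C@@]2(C)O)[C@@H]1C(=C)C | intermediate
17 | 3-methylbut-3-enoic acid | C=C(C)CC(=O)O | starting material
18 | (3S,3aS,4R,6S,7R,7aR)-6-ethenyl-3-hydroxy-3,6-dimethyl-2-oxo-7-(prop-1-en-2-yl)octahydro-1-benzofuran-4-yl 3-methylbut-3-enoate | C=C[C@]1(C)C[C@@H](OC(=O)CC(=C)C)[C@H]2[C@H](OC(=O)[C@@]2(C)O)[C@@H]1C(=C)C | intermediate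
19 | acetic anhydride | CC(=O)OC(C)=O | starting material
20 | (3S,3aS,4R,6S,7R,7aR)-3-(acetyloxy)-6-ethenyl-3,6-dimethyl-2-oxo-7-(prop-1-en-2-yl)octahydro-1-benzofuran-4-yl 3-methylbut-3-enoate | C=C[C@]1(C)C[C@@H](OC(=O)CC(=C)C)[C@H]2[C@H](OC(=O)[C@@]2(C)OC(C)=O)[C@@H]1C(=C)C | target

**Step count and risks**

Total step count: 11. Longest linear sequence: 11 steps (1 to 20).

Steps most likely to fail:

- **Step 7.** The cycloaddition may be too slow because the dienophile is unactivated, the diene terminus carries an inside methyl group and the ester must adopt its s-cis form. A [1,5]-hydrogen shift of the Z-methyl diene, loss of the silyl enol ether or exo (trans-fused) closure could then compete. The fallback activates the dienophile with a carbonyl group and converts it afterwards; it sets out from 9 and comes back at 14. Ruthenium-catalysed Z-selective addition of 9 to but-3-yn-2-ol would give the (1Z)-3-hydroxybut-1-en-1-yl ester F1. Oxidation with Dess–Martin periodinane would give the (1Z)-3-oxobut-1-en-1-yl ester F2. Silylene closure as in step 6 would give the dioxasiline F3. A normal-electron-demand intramolecular Diels–Alder reaction near 100 °C, with the acetyl group endo, would give the acetyl-substituted cycloadduct F4. Methylenation of the methyl ketone with Cp2Ti(μ-Cl)(μ-CH2)AlMe2 would then return to 14.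

- **Step 10.** Activation of the crowded axial alcohol may be slow, and anti elimination towards C7 or C9 may outrun substitution. The fallback replaces the redox condensation by a sulfonate displacement; it sets out from 16 and comes back at 18. Selective sulfonylation of the secondary alcohol with ClCH2SO2Cl and pyridine would give the chloromethanesulfonate F5. Displacement with the caesium salt of 17 (Cs2CO3, 18-crown-6, PhMe) from the open face would give 18 with inversion.

- **Step 6.** Ring closure onto the hindered tertiary alcohol may lag behind intermolecular silylation, or enolisation may occur at the γ-methyl group instead of C7. The fallback gives up the temporary ring and relies on acyclic control; it sets out from 11 and comes back at 15. Double silylation with Et3SiOTf and Et3N would give the bis(triethylsilyl) compound F6 (tertiary silyl ether plus (Z)-silyl dienol ether). Thermal intramolecular Diels–Alder reaction, with the diene face now governed by allylic strain at C11, would give the bis(triethylsilyl) cycloadduct F7. Global desilylation with HF·pyridine would return to 15.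

Further compounds
F1 | step 7 | (1Z)-3-hydroxybut-1-en-1-yl (2S,5E)-2-hydroxy-2,6-dimethyl-4-oxoocta-5,7-dienoate (carbinol centre of the butenyl group not controlled) | C[C@](O)(CC(=O)/C=C(\C)C=C)C(=O)O/C=C\C(C)O
F2 | step 7 | (1Z)-3-oxobut-1-en-1-yl (2S,5E)-2-hydroxy-2,6-dimethyl-4-oxoocta-5,7-dienoate | C[C@](O)(CC(=O)/C=C(\C)C=C)C(=O)O/C=C\C(C)=O
F3 | step 7 | (1Z)-3-oxobut-1-en-1-yl (4S)-4-methyl-6-[(1E)-2-methylbuta-1,3-dien-1-yl]-2,2-di(propan-2-yl)-4H-1,3,2-dioxasiline-4-carboxylate | C[C@]1(C(=O)O/C=C\C(C)=O)O[Si](C(C)C)(C(C)C)OC(/C=C(\C)C=C)=C1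
F4 | step 7 | 7-acetyl analogue of cycloadduct 14 (acetyl in place of prop-1-en-2-yl, same configuration) | C=C[C@]1(C)C=C2O[Si](C(C)C)(C(C)C)O[C@]3(C)C(=O)O[C@H]([C@@H]1C(C)=O)[C@H]23
F5 | step 10 | chloromethanesulfonate of the axial C4 hydroxyl of 16 | C=C[C@]1(C)C[C@H](OS(=O)(=O)CCl)[C@H]2[C@H](OC(=O)[C@@]2(C)O)[C@@H]1C(=C)C
F6 | step 6 | (1Z)-3-methylbuta-1,3-dien-1-yl (2S,3Z,5E)-2,6-dimethyl-2,4-bis[(triethylsilyl)oxy]octa-3,5,7-trienoate | CC[Si](CC)(CC)O[C@@](C)(/C=C(\O[Si](CC)(CC)CC)/C=C(\C)C=C)C(=O)O/C=C\C(C)=C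
F7 | step 6 | bis(triethylsilyl) analogue of cycloadduct 14 (C3 triethylsilyl ether and C4 triethylsilyl enol ether, same configuration) | C=C[C@]1(C)C=C(O[Si](CC)(CC)CC)[C@H]2[C@H](OC(=O)[C@@]2(C)O[Si](CC)(CC)CC)[C@@H]1C(=C)C
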